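## The problem

Griffinone C is a (2S)-flavanone: a chroman-4-one (rings A and C) with an unsubstituted phenyl ring B on C2. Ring A carries a C-prenyl group at C8 and a tertiary 1,1-dimethylallyl ("reverse prenyl") ether at O7.

- **The stereocentre.** C2 is the only one. It is benzylic, bonded to O1 and β to the C4 ketone. Base or acid opens the O1–C2 bond by retro-oxa-Michael reaction to the achiral 2'-hydroxychalcone. No second stereocentre can control C2, so it has to be set by a catalyst and not stressed afterwards.
- **Ring A.** It is a contiguous 1,2,3,4-tetrasubstituted benzene (C4a acyl, C8a–O1, C8 prenyl, C7–O). C8 lies between the two oxygens and competes with the free C6 in any C–C bond formation on the ring.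
- **The sensitive groups.** The O7–CMe2–CH=CH2 ether cannot be made by SN2. It ionises with protic or Lewis acids, is cleaved by Pd(0) on prolonged contact, and above roughly 100 °C undergoes aromatic Claisen rearrangement to C6. The C8 prenyl olefin cyclises onto a free O7–H under acid. Three different C=C bonds rule out late hydrogenation.
- **The feature that makes the key step possible.** In ring C, C2 carries only H, O1 and ring B, and C3 is an unsubstituted CH2 next to C4=O. The target is therefore the formal adduct of phenyl–H across C2=C3 of a 4H-chromen-4-one, with C2 as the β-carbon of the enone O1–C2=C3–C4=O. That chromone is achiral and stable to base and heat.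
- **A second feature.** O7–C(Me)2–CH=CH2 and C8–CH2–CH=CMe2 are the same C5 unit before and after a [3,3] shift across the C7–C8 bond. One reagent can therefore supply both groups.

## Retrosynthesis

**10 ⇒ 8 + 9 (cut C2–C1′).** Griffinone C 10 is cut between C2 and ring B, giving the fully substituted chromone 8 and phenylboronic acid 9. The neighbouring cut, O1–C2, leads to a chalcone whose ring closure is reversible and is the very pathway of racemisation. The C2–C1′ cut instead forms a C–C bond that cannot reopen. The precursor 8 is achiral, and it may be heated or treated with base without consequence for configuration. The forward reaction must add phenyl to one face of C2=C3, leave two isolated olefins and an allylic aryl ether alone, and run near neutral pH at room temperature. Placing it last means that C2 sees no further reagent.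

**8 ⇒ 7 + 3 (cut O7–CMe2).** The tertiary ether is cut to phenol 7 and the mixed carbonate 3. A 1,1-dimethyl-π-allyl palladium species is attacked by phenoxide at its substituted terminus under kinetic control. This makes in one step a bond that SN2 chemistry cannot make, and at 0 °C, well below the Claisen threshold. The forward reaction must be stopped before Pd(0) equilibrates the product to the linear prenyl ether.

**7 ⇒ 5, through 6 (cut C8–CH2).** The C8 prenyl group is traced to the O7 1,1-dimethylallyl ether 5 by an aromatic Claisen rearrangement through dienone 6. Direct C-prenylation of a 7-hydroxychromone would give O-alkylation and C6/C8 mixtures. The [3,3] shift delivers the C5 unit only ortho to O7, with the allyl inversion that turns a reverse prenyl ether into a normal prenyl group. The chromone stage is chosen over the flavanone stage for two reasons. There is no C2 stereocentre to lose at 130 °C. The aromatic benzo-γ-pyrone also gives the C7–C8 bond the higher π-bond order, which should direct migration to C8 rather than C6. The para position, C4a, is blocked.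

**5 ⇒ 4 + 3; 3 ⇒ 1 (via 2).** Ether 5 comes from commercial 7-hydroxychromone 4 and the same carbonate 3, by the same palladium etherification. Carbonate 3 is made from 2-methylbut-3-en-2-ol 1 through its lithium alkoxide 2 and Boc2O. The whole target is thus assembled from 4, two equivalents of one C5 reagent and one arylboronic acid.

## Roads not taken

**Alternative 1:** Cut O1–C2 (the most obvious route). Claisen–Schmidt condensation of acetophenone A2 with the B-ring aldehyde would give 2'-hydroxychalcone A1, and 6-endo oxa-Michael closure would give 10. The closure is reversible and is the same pathway by which the product racemises, so the configuration is set under equilibrating conditions. The 4'-alkoxy donor makes the enone of A1 a poor acceptor, and the 3'-prenyl group crowds the nucleophilic OH. Catalytic variants with high selectivity rely on an extra activating ester at C3, whose removal needs hot acid. That would destroy the tertiary allyl ether and cyclise the prenyl group. A2 needs the same etherification/Claisen/etherification sequence as the chosen route, so no step is saved.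

**Alternative 2:** Cut the C2–H and C3–H bonds. Flavone A3 would be reduced at C2=C3 by asymmetric hydrogenation or conjugate reduction. A3 has four C=C bonds, and the push–pull C2=C3 bond is the least reactive of them. The monosubstituted vinyl group would be hydrogenated first. Flavone hydrogenations also tend to run on to the flavan-4-ol, which would add a re-oxidation. Building A3 requires a diketone cyclodehydration in acid, incompatible with the O7 ether, so the ether would have to be introduced after the stereocentre.

**Alternative 3:** Cut O7–CMe2 by a [3,3] shift in the opposite direction. The dearomatised 8,8-diprenyl dienone A4 would be heated so that one prenyl group moves from C8 to O7 with allyl inversion, driven by re-aromatisation of ring A. This would form the tertiary ether without any O-alkylation. However, A4 needs two C-alkylations at C8 of a 7-oxidoflavanone under basic conditions that racemise C2 and compete with O- and C6-alkylation. The position of the equilibrium is also not secured: aromaticity favours 10, while the trisubstituted olefin and the vinylogous-ester stabilisation favour A4. Any temperature that drives the shift also opens the onward Claisen path from 10 to C6.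

Key step: step 5

Assumption: the sense of induction in step 5 is taken from the quadrant model for Rh/(S)-biaryl-bisphosphine additions to cyclic enones (the face that gives (S)-3-arylcyclohexanones maps onto 2S here). It is to be checked on unsubstituted chromone, and the ligand antipode used if the check shows the opposite sense.

## Route

Step 1
Reactants: 1 2-methylbut-3-en-2-ol
Product: 3 tert-butyl (2-methylbut-3-en-2-yl) carbonate, via lithium 2-methylbut-3-en-2-olate 2 (not isolated)
Conditions: n-BuLi (1.05 equiv), THF, −78 → 0 °C; then Boc2O (1.1 equiv), 0 °C → rt
Reagents that add atoms: di-tert-butyl dicarbonate, CC(C)(C)OC(=O)OC(=O)OC(C)(C)C; n-butyllithium, [Li]CCCC (lithium of 2 only)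
Why: O-acylation of a tertiary lithium alkoxide by Boc2O gives the mixed carbonate; the alkoxide is needed because the free tertiary alcohol is too hindered to react cleanly.

Step 2
Reactants: 4 7-hydroxy-4H-chromen-4-one; 3 tert-butyl (2-methylbut-3-en-2-yl) carbonate
Product: 5 7-[(2-methylbut-3-en-2-yl)oxy]-4H-chromen-4-one
Conditions: Pd(PPh3)4 (2 mol %), 3 (1.3 equiv), THF, 0 °C
Reagents that add atoms: none
Why: Decarboxylative Tsuji–Trost O-allylation: Pd(0) ionises 3 to a 1,1-dimethyl-π-allyl complex, CO2 and tert-butoxide, which deprotonates the acidic 7-OH. The phenoxide attacks the more substituted allyl terminus under kinetic control to give the tertiary ether, and low temperature and short contact time should prevent equilibration to the linear prenyl ether.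

Step 3
Reactants: 5 7-[(2-methylbut-3-en-2-yl)oxy]-4H-chromen-4-one
Product: 7 7-hydroxy-8-(3-methylbut-2-en-1-yl)-4H-chromen-4-one, via 8-(3-methylbut-2-en-1-yl)-4H-chromene-4,7(8H)-dione 6 (not isolated)
Conditions: PhNEt2, 130 °C, Ar
Reagents that add atoms: none
Why: Aromatic Claisen rearrangement: a chair-like [3,3] shift gives ortho-dienone 6, which tautomerises to phenol 7. Migration should favour C8 over C6 because the C7–C8 bond of the benzo-γ-pyrone has the higher double-bond character (as in the 7-oxycoumarin series) and C4a is blocked; the amine solvent suppresses ionisation of the ether and acid-catalysed chroman formation.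

Step 4
Reactants: 7 7-hydroxy-8-(3-methylbut-2-en-1-yl)-4H-chromen-4-one; 3 tert-butyl (2-methylbut-3-en-2-yl) carbonate
Product: 8 7-[(2-methylbut-3-en-2-yl)oxy]-8-(3-methylbut-2-en-1-yl)-4H-chromen-4-one
Conditions: Pd(PPh3)4 (5 mol %), 3 (1.5 equiv), THF, 0 °C; work-up and concentration below 30 °C
Reagents that add atoms: none
Why: The same decarboxylative Tsuji–Trost O-allylation, now on an ortho-substituted phenoxide; attack at the tertiary terminus of the π-allyl is kinetically preferred and the prenyl olefin is inert to Pd(0). All later handling stays below the Claisen threshold of the new ether.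

Step 5
Reactants: 8 7-[(2-methylbut-3-en-2-yl)oxy]-8-(3-methylbut-2-en-1-yl)-4H-chromen-4-one; 9 phenylboronic acid
Product: 10 (2S)-7-[(2-methylbut-3-en-2-yl)oxy]-8-(3-methylbut-2-en-1-yl)-2-phenyl-2,3-dihydro-4H-chromen-4-one (Griffinone C)
Conditions: [Rh(OH)(cod)]2 (1.5 mol %), (S)-MeO-F12-BIPHEP (3.3 mol %), 9 (3 equiv), toluene/H2O (10:1), 20 °C
Reagents that add atoms: none
Why: Rh(I)-catalysed asymmetric 1,4-addition of an arylboronic acid to an enone (Hayashi–Miyaura reaction), a reaction type established for 4H-chromen-4-ones as a direct entry to 2-arylchroman-4-ones. Phenyl is transmetalated from boron to the bisphosphine–Rh–OH complex, C2=C3 of 8 coordinates and inserts so that phenyl goes to C2 and Rh to C3 (oxa-π-allyl enolate), and water then protonates C3 (a CH2, so no second stereocentre) and regenerates Rh–OH. No ring is closed; ring C only changes from pyranone to dihydropyranone. The single new stereocentre C2 is set under catalyst control: the C2-symmetric (S)-biaryl bisphosphine shields one enantioface of the planar chromone, and the face predicted by the quadrant model for cyclic enones gives 2S. Chemoselectivity rests on the substrate, since only C2=C3 is conjugated to C4=O and can accept the aryl–Rh nucleophile, while the trisubstituted prenyl olefin and the neopentyl-type vinyl group are unactivated. 1,2-Addition to C4=O of 8 or of the product ketone should be held back by the electron-poor ligand and the low temperature. The medium is close to neutral at 20 °C, so neither opening of O1–C2 to the chalcone nor the Claisen shift of the O7 group to C6 should intervene, and no later step can erode C2.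

## Compound list

1 | 2-methylbut-3-en-2-ol | C=CC(C)(C)O | starting material
2 | lithium 2-methylbut-3-en-2-olate | [Li+].[O-]C(C)(C)C=C | intermediate (not isolated)
3 | tert-butyl (2-methylbut-3-en-2-yl) carbonate | C=CC(C)(C)OC(=O)OC(C)(C)C | intermediate
4 | 7-hydroxy-4H-chromen-4-one | O=c1ccoc2cc(O)ccc12 | starting material
5 | 7-[(2-methylbut-3-en-2-yl)oxy]-4H-chromen-4-one | C=CC(C)(C)Oc1ccc2c(c1)occc2=O | intermediate
6 | 8-(3-methylbut-2-en-1-yl)-4H-chromene-4,7(8H)-dione | CC(C)=CCC1C(=O)C=CC2=C1OC=CC2=O | intermediate (not isolated)
7 | 7-hydroxy-8-(3-methylbut-2-en-1-yl)-4H-chromen-4-one | CC(C)=CCc1c(O)ccc2c1occc2=O | intermediate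
8 | 7-[(2-methylbut-3-en-2-yl)oxy]-8-(3-methylbut-2-en-1-yl)-4H-chromen-4-one | C=CC(C)(C)Oc1ccc2c(c1CC=C(C)C)occc2=O | intermediate
9 | phenylboronic acid | OB(O)c1ccccc1 | starting material
10 | (2S)-7-[(2-methylbut-3-en-2-yl)oxy]-8-(3-methylbut-2-en-1-yl)-2-phenyl-2,3-dihydro-4H-chromen-4-one (Griffinone C) | C=CC(C)(C)Oc1ccc2c(c1CC=C(C)C)O[C@H](c1ccccc1)CC2=O | target

## Step count and risk

Total: 5 steps. Longest linear sequence: 5 steps (1 → 3 → 5 → 7 → 8 → 10), or 4 steps counted from chromone 4.

**Step 5 (key step).** Three things may go wrong. Aryl–Rh may add to the vinyl group of the O7 ether and then eliminate the aryloxide, which would remove the O7 substituent. The olefins may bind the catalyst and slow the conjugate addition, so that 1,2-addition to C4=O competes. The electron-rich, 8-substituted chromone may react with lower facial selectivity than the parent.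
Fallback: the arylation is moved ahead of the sensitive ether. Phenol 7 is silylated (TBSCl, imidazole, DMF) to 7-[(tert-butyldimethylsilyl)oxy]-8-(3-methylbut-2-en-1-yl)-4H-chromen-4-one F1. The same Rh-catalysed addition of 9 gives (2S)-7-[(tert-butyldimethylsilyl)oxy]-8-(3-methylbut-2-en-1-yl)-2-phenyl-2,3-dihydro-4H-chromen-4-one F2. Fluoride buffered with acetic acid (TBAF/AcOH, THF, 0 °C) releases (2S)-7-hydroxy-8-(3-methylbut-2-en-1-yl)-2-phenyl-2,3-dihydro-4H-chromen-4-one F3. The palladium etherification of step 4 with 3 at 0 °C, where the acidic phenol buffers the alkoxide, then gives 10.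

**Step 3.** Part of the migration may go to C6, and the tertiary ether may fragment thermally to 4 and isoprene before it rearranges.
Fallback: the C8–C bond is made by cross-coupling instead of a sigmatropic shift. Chromone 4 is iodinated at its most nucleophilic position (I2, KI, aqueous NH3) to 7-hydroxy-8-iodo-4H-chromen-4-one F4. An α-selective, ligand-controlled Suzuki–Miyaura coupling with 3-methylbut-2-enylboronic acid pinacol ester (Pd, bulky biarylphosphine, K3PO4, aqueous THF, 40 °C) then gives 7. Steps 2 and 3 are bypassed.

**Step 4.** Attack of the hindered, weakly nucleophilic phenoxide may be slow, so that Pd(0) re-ionises the product and funnels it to the linear prenyl ether or back to 7.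
Fallback: the tertiary C–O bond is made by copper-catalysed propargylic substitution. Phenol 7 is treated with 2-methylbut-3-yn-2-yl trifluoroacetate (CuCl2 cat., DBU, MeCN, 0 °C) to give 7-[(2-methylbut-3-yn-2-yl)oxy]-8-(3-methylbut-2-en-1-yl)-4H-chromen-4-one F5. Semi-hydrogenation (H2, Lindlar catalyst, quinoline, EtOAc) then gives 8.

**Step 2.** The 7-oxychromone is a good leaving group, so Pd-mediated equilibration of the branched ether to the linear one may be faster than with ordinary phenols.
Fallback: the same two-stage sequence. Chromone 4 is propargylated (2-methylbut-3-yn-2-yl trifluoroacetate, CuCl2 cat., DBU, MeCN, 0 °C) to 7-[(2-methylbut-3-yn-2-yl)oxy]-4H-chromen-4-one F6. Lindlar semi-hydrogenation then gives 5.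

## Further compounds

F1 | step 5 | 7-[(tert-butyldimethylsilyl)oxy]-8-(3-methylbut-2-en-1-yl)-4H-chromen-4-one | CC(C)=CCc1c(O[Si](C)(C)C(C)(C)C)ccc2c1occc2=O
F2 | step 5 | (2S)-7-[(tert-butyldimethylsilyl)oxy]-8-(3-methylbut-2-en-1-yl)-2-phenyl-2,3-dihydro-4H-chromen-4-one | CC(C)=CCc1c(O[Si](C)(C)C(C)(C)C)ccc2c1O[C@H](c1ccccc1)CC2=O
F3 | step 5 | (2S)-7-hydroxy-8-(3-methylbut-2-en-1-yl)-2-phenyl-2,3-dihydro-4H-chromen-4-one | CC(C)=CCc1c(O)ccc2c1O[C@H](c1ccccc1)CC2=O
F4 | step 3 | 7-hydroxy-8-iodo-4H-chromen-4-one | O=c1ccoc2c(I)c(O)ccc12
F5 | step 4 | 7-[(2-methylbut-3-yn-2-yl)oxy]-8-(3-methylbut-2-en-1-yl)-4H-chromen-4-one | C#CC(C)(C)Oc1ccc2c(c1CC=C(C)C)occc2=O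
F6 | step 2 | 7-[(2-methylbut-3-yn-2-yl)oxy]-4H-chromen-4-one | C#CC(C)(C)Oc1ccc2c(c1)occc2=O
A1 | alternative 1 | (E)-1-[2-hydroxy-4-[(2-methylbut-3-en-2-yl)oxy]-3-(3-methylbut-2-en-1-yl)phenyl]-3-phenylprop-2-en-1-one | C=CC(C)(C)Oc1ccc(C(=O)/C=C/c2ccccc2)c(O)c1CC=C(C)C
A2 | alternative 1 | 1-[2-hydroxy-4-[(2-methylbut-3-en-2-yl)oxy]-3-(3-methylbut-2-en-1-yl)phenyl]ethan-1-one | C=CC(C)(C)Oc1ccc(C(C)=O)c(O)c1CC=C(C)C
A3 | alternative 2 | 7-[(2-methylbut-3-en-2-yl)oxy]-8-(3-methylbut-2-en-1-yl)-2-phenyl-4H-chromen-4-one | C=CC(C)(C)Oc1ccc2c(c1CC=C(C)C)oc(-c1ccccc1)cc2=O
A4 | alternative 3 | (2S)-8,8-bis(3-methylbut-2-en-1-yl)-2-phenyl-2,3-dihydro-4H-chromene-4,7(8H)-dione | CC(C)=CCC1(CC=C(C)C)C(=O)C=CC2=C1O[C@H](c1ccccc1)CC2=O
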